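Your four flasks are read first at 80 min, and the question there is what fraction of each charge of Q has become L. They differ in that charge, with G held at 80 mM as in both earlier runs.

| setting | alder | ash | beta | epsilon | gamma | alpha |
|---|---|---|---|---|---|---|
| Q | 0.14 M | 1.1 M | 0.25 M | 0.80 M | 0.50 M | 0.12 M |
| G | 80 mM (held) | 80 mM (held) | 80 mM (held) | 80 mM (held) | 80 mM (held) | 80 mM (held) |
| remark | run made earlier | run made earlier |  |  |  |  |
| time |  |  | 80 min | 80 min | 80 min | 80 min |

| run | time / min | L / % |
|---|---|---|
| alder | 2.00 | 0 |
| alder | 6.00 | 1.6 |
| alder | 12.0 | 4.2 |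
| alder | 15.0 | 5.7 |
| alder | 25.0 | 12.3 |
| alder | 30.0 | 14.5 |
| alder | 40.0 | 22.8 |
| ash | 2.00 | 0.6 |
| ash | 6.00 | 0.2 |
| ash | 12.0 | 2.4 |
| ash | 15.0 | 1.6 |
| ash | 25.0 | 2.9 |
| ash | 30.0 | 5.2 |
| ash | 40.0 | 7.3 |

(readings scatter by 1 percentage point)

* ranking by amount of L, in percent of the Q charged, from high to low, at 80 min (beta / epsilon / gamma / alpha)
* the same order at 5.0 h (beta / epsilon / gamma / alpha)
* the amount of L, in percent of the Q charged of the flask you put first, at 80 min
* the amount of L, in percent of the Q charged of the flask you put last, at 80 min

- at the start none of G is in solution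

Alpha has a close neighbour in the alder run, charged at 0.14 M against alpha's 0.12 M, so you start from alder and ask how far the charge moves the fraction. The ash run shows this. With 7.86 times alder's charge, ash has turned 7.3% of its charge into L at 40.0 min, against alder's 22.8%. Counted as amount, that is 2.52 times alder's L, so L does not keep pace with the charge.

Now divide alder's fraction by ash's at the same time, so that both runs have had equal time. The quotient reads 4.24, 2.79 and 3.12 at 25.0 min, 30.0 min and 40.0 min. These are readings with a scatter of 1 percentage point on ash's small numbers, and each belongs to its own time, since the quotient need not stay the same as the clock runs.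

So I take this rule for flasks read at 40.0 min under this G: the fraction goes as one over the charge plus a fixed amount. The last quotient gives that amount as 0.312 M, a reading that carries the scatter. This is the bend charge, the charge at which the fraction has fallen to half its value for a very small charge.

Alpha and alder differ by 0.0200 M, far less than that, so alpha at 40.0 min should stand at 23.9%, just above alder. My reckoning gives ratios, not heights, and for 80 min I must assume that the amount read at 40.0 min still serves: then the order is alpha, beta, gamma, epsilon, and alpha's fraction is 2.57 times epsilon's. I carry that order to 5.0 h with less trust, since the runs stop at 40.0 min.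

The forecast says alpha > beta > gamma > epsilon at 80 min, with 43% and 17.5%, a ratio of 2.46 against my 2.57, and alpha > beta > gamma > epsilon at 5.0 h, on the ground that “Percent conversion falls as Q rises.”

At 80.0 min the flasks stand in the order alpha > beta > gamma > epsilon, with alpha at 42.1% and epsilon at 17.3%, a ratio of 2.43, and at 5.0 h the order is alpha > beta > gamma > epsilon.

    Q ⇌ E (K = 19.0, k = 1.80 × 10⁻⁴ s⁻¹)
    E ⇌ J (K = 0.690, k = 9.14 × 10⁻⁵ s⁻¹)
    Q + X → L (k = 0.00636 M⁻¹ s⁻¹)
    X + J ⇌ D (K = 31.0 M⁻¹, k = 0.00295 M⁻¹ s⁻¹)
    G ⇌ X, rate k5*(csat - [X]) (kL = 4.76 × 10⁻⁴ s⁻¹)

At that time the dissolved X stands at 0.0524 M in alpha and 0.0157 M in epsilon, with G held at 80 mM. Put the bend charge to use on gamma: it turns epsilon's 17.3% into 23.7%, and gamma stands at 24.0%.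

(Readings and results were generated by integration for an exercise, noise included.)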